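**Retrosynthetic overview**
1. Target 29 ⇒ two Wittig olefinations (C11=C12 and C11'=C12'): triol C15 aldehyde 24 (ring A) + C10 bis(phosphonium) salt 27 + ε C15 aldehyde 18 (ring E).
2. 18 and 24 both ⇒ (3R,6R)-3-hydroxy-α-ionone 15. 18 needs only a two-carbon extension; 24 needs the ε→β double-bond shift, hydroxyl-directed epoxidation, inversion at C3 and epoxide→trans-diol hydrolysis, then the same extension.
3. 15 ⇒ acyclic (8R)-silyloxy trienone 12 by one proton-initiated ψ-end→ε-ring cyclisation (C1–C6 bond, the lycopene-cyclase event) in which C3 controls C6.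
4. 12 ⇒ (R)-epichlorohydrin 1, isopropenyl Grignard 2, acetylide 5, Me3Al 7 and methyl vinyl ketone 11.
5. Ring order: the single carbocycle-forming step (step 6) gives ring E directly and, after divergence, ring A; the oxirane made in step 10 is opened again in step 11.

Assumption: ring positions use carotenoid numbering (C1 = CMe2, C3 = CH–O, C5 = ring carbon bearing CH3, C6 = ring carbon bearing the chain, chain C7 onward); (R)-epichlorohydrin and the C10 dialdehyde 25 are taken as purchasable.

**Route**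

Step 1
Reactants: 1 (R)-epichlorohydrin; 2 isopropenylmagnesium bromide
Product: 4 (R)-2-(2-methylprop-2-en-1-yl)oxirane, via chlorohydrin 3 (not isolated)
Conditions: CuI (10 mol%), THF, −40 to −20 °C; aq. NH4Cl; crude + NaOH (powder), Et2O, rt
Reagents that add atoms: isopropenylmagnesium bromide (2), CC(=C)[Mg]Br
Why: Copper-catalysed Grignard opening of the epoxide at its CH2 terminus, then Williamson closure onto CH2Cl; the stereocentre is never a reacting carbon, so (R) is carried over.

Step 2
Reactants: 4 (R)-2-(2-methylprop-2-en-1-yl)oxirane; 5 lithium acetylide–ethylenediamine complex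
Product: 6 (R)-6-methylhept-6-en-1-yn-4-ol
Conditions: DMSO, 15 °C → rt; aq. NH4Cl
Reagents that add atoms: lithium acetylide (from 5), [Li]C#C
Why: SN2 opening of the terminal epoxide at CH2 by acetylide; the carbinol centre is untouched.

Step 3
Reactants: 6 (R)-6-methylhept-6-en-1-yn-4-ol; 7 trimethylaluminium
Product: 9 (4R,1E)-1-iodo-2,6-dimethylhepta-1,6-dien-4-ol, via alkenylalane 8 (not isolated)
Conditions: Me3Al (3 equiv), Cp2ZrCl2 (0.25 equiv), CH2Cl2, 0 °C → rt; then I2, THF, −30 °C
Reagents that add atoms: trimethylaluminium (7), C[Al](C)C; iodine, II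
Why: Negishi zirconium-catalysed syn-carboalumination of the terminal alkyne (CH3 to the internal carbon, Al to the terminus) and iodinolysis with retention fix the E trisubstituted alkene; the 1,1-disubstituted alkene does not react with Me3Al/Cp2ZrCl2.

Step 4
Reactants: 9 (4R,1E)-1-iodo-2,6-dimethylhepta-1,6-dien-4-ol
Product: 10 tert-butyl{[(4R,1E)-1-iodo-2,6-dimethylhepta-1,6-dien-4-yl]oxy}diphenylsilane
Conditions: TBDPSCl, imidazole, DMF, rt
Reagents that add atoms: tert-butyl(chloro)diphenylsilane, CC(C)(C)[Si](Cl)(c1ccccc1)c1ccccc1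
Why: Routine O-silylation; it gives an acid-stable, non-participating ether so that the allylic C3–O bond formed in step 6 does not ionise.

Step 5
Reactants: 10 silyl ether of 9; 11 methyl vinyl ketone
Product: 12 (3E,5E,8R)-8-{[tert-butyl(diphenyl)silyl]oxy}-6,10-dimethylundeca-3,5,10-trien-2-one
Conditions: Pd(OAc)2 (5 mol%), Bu4NCl, K2CO3, DMF, 40 °C
Reagents that add atoms: methyl vinyl ketone (11), C=CC(C)=O
Why: Heck reaction of the alkenyl iodide (retention at the vinyl carbon, E-selective β-hydride elimination) gives the E,E-dienone; insertion into the pendant isopropenyl group cannot compete because palladium sits trans to the tether and ring closure would need a trans-cyclohexene.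

Step 6
Reactants: 12 (3E,5E,8R)-8-silyloxy-6,10-dimethylundeca-3,5,10-trien-2-one
Product: 15 (E)-4-[(1R,4R)-4-hydroxy-2,6,6-trimethylcyclohex-2-en-1-yl]but-3-en-2-one [(3R,6R)-3-hydroxy-α-ionone], via cyclohexyl cation 13 (not isolated), via silyl ether 14 (not isolated)
Conditions: MeSO3H (3 equiv), CH2Cl2, −40 → −20 °C; Et3N, −40 °C; then Bu4NF/AcOH (1:1), THF, rt
Reagents that add atoms: none
Why: Proposed new method: Markovnikov protonation of the isopropenyl group gives the C1 tertiary cation, which is captured by C6 of the E C5=C6 bond through a chair transition state with the C3 silyloxy group equatorial (axial would clash with the axial C1 methyl) and the dienone chain equatorial, so C6 forms trans to C3 (3R → 6R); kinetic loss of a C4 proton from cation 13 gives the ε-type alkene, and buffered fluoride then frees the alcohol without touching C6; the closest known reaction is the acid cyclisation of pseudoionone to α-ionone (cationic polyene cyclisation with 1,4-induction from an existing ring substituent).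

Step 7
Reactants: 15 (3R,6R)-3-hydroxy-α-ionone; 16 diethyl cyanomethylphosphonate
Product: 17 (2E,4E)-5-[(1R,4R)-4-hydroxy-2,6,6-trimethylcyclohex-2-en-1-yl]-3-methylpenta-2,4-dienenitrile
Conditions: NaH (1.5 equiv), 16 (1.6 equiv), THF, 0 °C → rt; 9E isomer separated on SiO2
Reagents that add atoms: diethyl cyanomethylphosphonate (16), CCOP(=O)(CC#N)OCC
Why: Horner–Wadsworth–Emmons olefination of the methyl ketone; the weakly basic phosphonate anion leaves C6–H and the free hydroxyl alone, and the E isomer predominates.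

Step 8
Reactants: 17 ε C15 nitrile
Product: 18 (2E,4E)-5-[(1R,4R)-4-hydroxy-2,6,6-trimethylcyclohex-2-en-1-yl]-3-methylpenta-2,4-dienal
Conditions: i-Bu2AlH (3 equiv), CH2Cl2, −78 °C; aq. KNaC4H4O6 (Rochelle salt), then wet SiO2
Reagents that add atoms: water, O
Why: Partial hydride reduction of the nitrile to the aluminium aldimine, hydrolysed to the enal on work-up; no stereocentre is involved.

Step 9
Reactants: 15 (3R,6R)-3-hydroxy-α-ionone
Product: 19 (E)-4-[(4S)-4-hydroxy-2,6,6-trimethylcyclohex-1-en-1-yl]but-3-en-2-one [(3S)-3-hydroxy-β-ionone]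
Conditions: NaOMe (0.3 equiv), MeOH, 50 °C
Reagents that add atoms: none
Why: Base-mediated prototropic shift: deprotonation at C6 (γ to the enone and allylic) gives the extended dienolate, which is reprotonated at C4 to the fully conjugated β-isomer; C6 chirality is erased on purpose and C3 is untouched (R becomes S only through a priority change).

Step 10
Reactants: 19 (3S)-3-hydroxy-β-ionone
Product: 20 (E)-4-[(1S,4R,6R)-4-hydroxy-2,2,6-trimethyl-7-oxabicyclo[4.1.0]heptan-1-yl]but-3-en-2-one [(3R,5R,6S)-5,6-epoxy-3-hydroxy-5,6-dihydro-β-ionone, epoxide syn to OH]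
Conditions: VO(acac)2 (5 mol%), t-BuOOH (1.5 equiv), CH2Cl2, 0 °C → rt
Reagents that add atoms: tert-butyl hydroperoxide, CC(C)(C)OO
Why: Hydroxyl-directed vanadium-catalysed epoxidation of the homoallylic alcohol delivers oxygen to the C5=C6 face syn to 3-OH, setting 5R and 6S; the electron-poor enone alkene is inert.

Step 11
Reactants: 20 syn-epoxy alcohol
Product: 22 (3S,5S,6S)-5,6-dihydroxy-3-(4-nitrobenzoyloxy)-5,6-dihydro-β-ionone, via anti-epoxy ester 21 (not isolated)
Conditions: 4-O2NC6H4CO2H, PPh3, DIAD, THF, 0 °C → rt; then 1 M aq. H2SO4, 0 °C → rt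
Reagents that add atoms: 4-nitrobenzoic acid, OC(=O)c1ccc(cc1)[N+](=O)[O-]; water, O
Why: Mitsunobu SN2 inversion at C3 (3R → 3S), then acid-catalysed epoxide hydrolysis in which the C5–O bond breaks (tertiary, whereas C6 is deactivated by the enone) and oxygen enters anti at C5 (5R → 5S, by water or through the bridged aroyloxonium ion) while C6 keeps its oxygen (6S), giving the trans-diol.

Step 12
Reactants: 22 diol ester ketone; 16 diethyl cyanomethylphosphonate
Product: 23 (2E,4E)-5-[(1S,2S,4S)-1,2-dihydroxy-2,6,6-trimethyl-4-(4-nitrobenzoyloxy)cyclohexyl]-3-methylpenta-2,4-dienenitrile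
Conditions: NaH (1.5 equiv), 16 (1.6 equiv; anion preformed, no free NaH), THF, 0 °C → rt; 9E isomer separated
Reagents that add atoms: diethyl cyanomethylphosphonate (16), CCOP(=O)(CC#N)OCC
Why: Horner–Wadsworth–Emmons olefination of the methyl ketone; the stabilised anion is too weak a base to ionise the tertiary alcohols, so the ring is not opened by retro-aldol cleavage.

Step 13
Reactants: 23 triol-ring C15 nitrile ester
Product: 24 (2E,4E)-3-methyl-5-[(1S,2S,4S)-1,2,4-trihydroxy-2,6,6-trimethylcyclohexyl]penta-2,4-dienal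
Conditions: i-Bu2AlH (7 equiv), CH2Cl2, −78 °C; aq. KNaC4H4O6 (Rochelle salt), then wet SiO2
Reagents that add atoms: water, O
Why: Hydride reduction turns the nitrile into the aldimine (hydrolysed to the enal) and removes the ester reductively in the same operation, the tertiary alcohols being held as aluminium alkoxides.

Step 14
Reactants: 25 (2E,4E,6E)-2,7-dimethylocta-2,4,6-trienedial
Product: 26 (2E,4E,6E)-2,7-dimethylocta-2,4,6-triene-1,8-diol
Conditions: NaBH4, MeOH/THF, 0 °C
Reagents that add atoms: none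
Why: 1,2-Reduction of both conjugated aldehydes by borohydride; alkene geometry is unaffected.

Step 15
Reactants: 26 C10 diol
Product: 27 [(2E,4E,6E)-2,7-dimethylocta-2,4,6-triene-1,8-diyl]bis(triphenylphosphonium) dibromide
Conditions: PPh3·HBr (2.1 equiv), MeOH, rt
Reagents that add atoms: triphenylphosphine hydrobromide, [Br-].c1ccc(cc1)[PH+](c1ccccc1)c1ccccc1
Why: Acid-promoted substitution of the primary allylic alcohols by triphenylphosphine, the standard way to allylic Wittig salts; the all-E triene is the thermodynamic product.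

Step 16
Reactants: 27 C10 bis(phosphonium) dibromide; 24 triol C15 aldehyde; 18 ε C15 aldehyde
Product: 29 (3S,5S,6S,3'R,6'R)-5,6-dihydro-β,ε-carotene-3,5,6,3'-tetrol (target), via C25 phosphonium salt 28 (not isolated)
Conditions: 27 (1.1 equiv), 24 (1.0 equiv), NaOMe (1.0 equiv), CH2Cl2/MeOH, −10 °C; then 18 (1.3 equiv), NaOMe (1.3 equiv), 0 °C → rt; then EtOH, reflux (Z → E)
Reagents that add atoms: none
Why: Two Wittig olefinations in sequence: the dicationic bis-salt is the stronger acid, so the first equivalent of base takes it only as far as the monocationic C25 salt 28, whose ylide then condenses with 18; the hindered 11Z/11'Z isomers revert thermally to all-E, and no stereocentre is touched.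

**Compound list**
1 | (R)-epichlorohydrin | ClC[C@H]1CO1 | starting material
2 | isopropenylmagnesium bromide | CC(=C)[Mg]Br | starting material
3 | (R)-1-chloro-4-methylpent-4-en-2-ol | ClC[C@H](O)CC(C)=C | intermediate (not isolated)
4 | (R)-2-(2-methylprop-2-en-1-yl)oxirane | C=C(C)C[C@@H]1CO1 | intermediate
5 | lithium acetylide–ethylenediamine complex | [Li]C#C.NCCN | starting material
6 | (R)-6-methylhept-6-en-1-yn-4-ol | C#CC[C@H](O)CC(C)=C | intermediate
7 | trimethylaluminium | C[Al](C)C | starting material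
8 | (E)-alkenyl(dimethyl)alane, O-dimethylaluminium alkoxide of 6 after methylalumination | C=C(C)C[C@@H](O[Al](C)C)C/C(C)=C/[Al](C)C | intermediate (not isolated)
9 | (4R,1E)-1-iodo-2,6-dimethylhepta-1,6-dien-4-ol | C=C(C)C[C@@H](O)C/C(C)=C/I | intermediate
10 | tert-butyl{[(4R,1E)-1-iodo-2,6-dimethylhepta-1,6-dien-4-yl]oxy}diphenylsilane | C=C(C)C[C@@H](O[Si](c1ccccc1)(c1ccccc1)C(C)(C)C)C/C(C)=C/I | intermediate
11 | methyl vinyl ketone | C=CC(C)=O | starting material
12 | (3E,5E,8R)-8-{[tert-butyl(diphenyl)silyl]oxy}-6,10-dimethylundeca-3,5,10-trien-2-one | C=C(C)C[C@@H](O[Si](c1ccccc1)(c1ccccc1)C(C)(C)C)C/C(C)=C/C=C/C(C)=O | intermediate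
13 | tertiary C5 cyclohexyl cation, (3S,6R), 3-OTBDPS, (E)-3-oxobut-1-enyl at C6 | C[C+]1C[C@H](O[Si](c2ccccc2)(c2ccccc2)C(C)(C)C)CC(C)(C)[C@H]1/C=C/C(C)=O | intermediate (not isolated)
14 | (E)-4-[(1R,4R)-4-{[tert-butyl(diphenyl)silyl]oxy}-2,6,6-trimethylcyclohex-2-en-1-yl]but-3-en-2-one | CC1=C[C@H](O[Si](c2ccccc2)(c2ccccc2)C(C)(C)C)CC(C)(C)[C@H]1/C=C/C(C)=O | intermediate (not isolated)
15 | (E)-4-[(1R,4R)-4-hydroxy-2,6,6-trimethylcyclohex-2-en-1-yl]but-3-en-2-one, (3R,6R)-3-hydroxy-α-ionone | CC1=C[C@H](O)CC(C)(C)[C@H]1/C=C/C(C)=O | intermediate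
16 | diethyl cyanomethylphosphonate | CCOP(=O)(CC#N)OCC | starting material
17 | (2E,4E)-5-[(1R,4R)-4-hydroxy-2,6,6-trimethylcyclohex-2-en-1-yl]-3-methylpenta-2,4-dienenitrile | CC1=C[C@H](O)CC(C)(C)[C@H]1/C=C/C(C)=C/C#N | intermediate
18 | (2E,4E)-5-[(1R,4R)-4-hydroxy-2,6,6-trimethylcyclohex-2-en-1-yl]-3-methylpenta-2,4-dienal | CC1=C[C@H](O)CC(C)(C)[C@H]1/C=C/C(C)=C/C=O | intermediate
19 | (E)-4-[(4S)-4-hydroxy-2,6,6-trimethylcyclohex-1-en-1-yl]but-3-en-2-one, (3S)-3-hydroxy-β-ionone | CC1=C(/C=C/C(C)=O)C(C)(C)C[C@@H](O)C1 | intermediate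
20 | (E)-4-[(1S,4R,6R)-4-hydroxy-2,2,6-trimethyl-7-oxabicyclo[4.1.0]heptan-1-yl]but-3-en-2-one, (3R,5R,6S) syn-epoxy alcohol | CC(=O)/C=C/[C@@]12O[C@]1(C)C[C@H](O)CC2(C)C | intermediate
21 | (3S,5R,6S)-5,6-epoxy-3-(4-nitrobenzoyloxy)-5,6-dihydro-β-ionone (epoxide anti to ester) | CC(=O)/C=C/[C@@]12O[C@]1(C)C[C@@H](OC(=O)c3ccc(cc3)[N+](=O)[O-])CC2(C)C | intermediate (not isolated)
22 | (1S,3S,4S)-3,4-dihydroxy-3,5,5-trimethyl-4-[(E)-3-oxobut-1-en-1-yl]cyclohexyl 4-nitrobenzoate, carotenoid (3S,5S,6S) | CC(=O)/C=C/[C@]1(O)C(C)(C)C[C@H](OC(=O)c2ccc(cc2)[N+](=O)[O-])C[C@]1(C)O | intermediate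
23 | (2E,4E)-5-[(1S,2S,4S)-1,2-dihydroxy-2,6,6-trimethyl-4-(4-nitrobenzoyloxy)cyclohexyl]-3-methylpenta-2,4-dienenitrile | N#C/C=C(C)/C=C/[C@]1(O)C(C)(C)C[C@H](OC(=O)c2ccc(cc2)[N+](=O)[O-])C[C@]1(C)O | intermediate
24 | (2E,4E)-3-methyl-5-[(1S,2S,4S)-1,2,4-trihydroxy-2,6,6-trimethylcyclohexyl]penta-2,4-dienal | O=C/C=C(C)/C=C/[C@]1(O)C(C)(C)C[C@H](O)C[C@]1(C)O | intermediate
25 | (2E,4E,6E)-2,7-dimethylocta-2,4,6-trienedial | O=C/C(C)=C/C=C/C=C(C)/C=O | starting material
26 | (2E,4E,6E)-2,7-dimethylocta-2,4,6-triene-1,8-diol | OC/C(C)=C/C=C/C=C(C)/CO | intermediate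
27 | [(2E,4E,6E)-2,7-dimethylocta-2,4,6-triene-1,8-diyl]bis(triphenylphosphonium) dibromide | [Br-].[Br-].c1ccccc1[P+](c1ccccc1)(c1ccccc1)C/C(C)=C/C=C/C=C(C)/C[P+](c1ccccc1)(c1ccccc1)c1ccccc1 | intermediate
28 | C25 all-E pentaenyl triphenylphosphonium bromide carrying the (3S,5S,6S)-trihydroxy ring (mono-Wittig product of 27 with 24) | [Br-].c1ccccc1[P+](c1ccccc1)(c1ccccc1)C/C(C)=C/C=C/C=C(C)/C=C/C=C(C)/C=C/[C@]1(O)C(C)(C)C[C@H](O)C[C@]1(C)O | intermediate (not isolated)
29 | (3S,5S,6S,3'R,6'R)-5,6-dihydro-β,ε-carotene-3,5,6,3'-tetrol | CC1=C[C@H](O)CC(C)(C)[C@H]1/C=C/C(C)=C/C=C/C(C)=C/C=C/C=C(C)/C=C/C=C(C)/C=C/[C@]1(O)C(C)(C)C[C@H](O)C[C@]1(C)O | target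

**Totals**
Total step count: 16. Longest linear sequence: 12 steps (1–6, 9–13, 16).

**Three steps most likely to fail**

Step 6 (key cyclisation). Possible failures are a 1,3-hydride shift from C3–H to the C1 cation, ionisation of the allylic silyl ether in the product, or proton loss toward C6 or the C5 methyl. The β- and γ-isomers from the last pathway are not wasted, since after desilylation the base of step 9 converges them on 19. The fallback sets out from 12 and starts the same C1–C6 closure with a soft metal electrophile instead of a proton. Treating 12 with Hg(OTf)2·PhNMe2 (divalent mercury) in MeNO2 at −20 °C, followed by aq. NaCl, gives the cyclised organomercurial chloride F1 through the same chair. Bu3SnH/AIBN then replaces HgCl by H, which comes back to the route at 14, desilylated as in step 6.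

Step 11 (Mitsunobu on a hindered epoxy alcohol, then hydrolysis). Elimination may compete with SN2 at C3, which is flanked by two quaternary centres.

Step 16 (sequential double Wittig on a bis-salt). Risks are statistical formation of the two symmetrical C40 products and Z isomers. The fallback sets out from 26 and replaces the dicationic bis-ylide by a neutral bis(phosphonate) used stepwise with isolation. PBr3 (Et2O, −10 °C) gives (2E,4E,6E)-1,8-dibromo-2,7-dimethylocta-2,4,6-triene F2, and Arbuzov reaction with P(OEt)3 (120 °C) gives the tetraethyl C10 bis(phosphonate) F3. Its mono-anion (KOt-Bu, 1 equiv, THF, −30 °C) condenses with 24 to give the C25 phosphonate F4, which is purified. A second E-selective Horner–Wadsworth–Emmons reaction with 18 (KOt-Bu, THF, −30 °C → rt) comes back to the route at 29.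

**Further compounds**
F1 | step 6 | chloro{[(3R,6S)-3-(tert-butyldiphenylsilyloxy)-α-ionon-16-yl]}mercury: compound 14 with one C1 methyl replaced by CH2HgCl, epimers at C1 | CC1=C[C@H](O[Si](c2ccccc2)(c2ccccc2)C(C)(C)C)CC(C)(C[Hg]Cl)[C@H]1/C=C/C(C)=O
F2 | step 16 | (2E,4E,6E)-1,8-dibromo-2,7-dimethylocta-2,4,6-triene | BrC/C(C)=C/C=C/C=C(C)/CBr
F3 | step 16 | tetraethyl [(2E,4E,6E)-2,7-dimethylocta-2,4,6-triene-1,8-diyl]bis(phosphonate) | CCOP(=O)(OCC)C/C(C)=C/C=C/C=C(C)/CP(=O)(OCC)OCC
F4 | step 16 | diethyl C25 all-E pentaenylphosphonate carrying the (3S,5S,6S)-trihydroxy ring (mono-olefination product of F3 with 24) | CCOP(=O)(OCC)C/C(C)=C/C=C/C=C(C)/C=C/C=C(C)/C=C/[C@]1(O)C(C)(C)C[C@H](O)C[C@]1(C)O
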